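The earlier runs and the new flask are simulated with constants of no real substance; scatter was added.

1. Take a small charge, 1 mM of catalyst on 1 M of solid substrate, in flask birch, and follow the ratio of target to isomer of the product.

| setting | birch | cedar | flask |
|---|---|---|---|
| solid substrate | 1 M | 1 M | 1.0 M |
| catalyst | 1 mM | 2 mM | 1.0 mM |
| remark | the very flask that is asked about, followed so far | run made earlier |  |
| time |  |  | 80 min |

- birch (time / min: target / %, isomer of the product / %, solid substrate / %): 1.33: 13.6, 1.6, 58.6; 2.00: 21.7, 3.7, 39.5; 4.00: 43.8, 16.6, 0.4; 6.00: 45.8, 25.7, 0; 10.0: 38.3, 38.3, 0.2; 15.0: 33.5, 47.8, 0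
- cedar (time / min: target / %, isomer of the product / %, solid substrate / %): 5.00: 44.7, 28.8, 0; 10.0: 33.4, 45.2, 1.1; 15.0: 29.9, 54.0, 0; 20.0: 27.1, 53.2, 0; 25.0: 28.6, 55.6, 0; 30.0: 28.3, 57.0, 0

(standard deviation of a reading: 1 percentage point)

- ratio of target to isomer of the product at 1.0 min
- ratio of target to isomer of the product at 10 min
- ratio of target to isomer of the product at 80 min
- which of target and isomer of the product there is more of at 80 min

- as a solid, counted per litre of solution: solid substrate
- the numbers in the tables scatter with a standard deviation of 1 percentage point
- at the start none of the solid substrate is in solution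

2. Draw the start of birch. At 1.33 min target reads 13.6% and isomer 1.6%, a ratio of 8.50; at 2.00 min the ratio reads 5.86. Call this stretch kinetic control. Leave the ratio at 1.0 min open, since a scatter of 1 percentage point sits on that small isomer reading.

3. Mark the knee in birch. Solid substrate reads 0.4% at 4.00 min, and target reads its highest, 45.8%, at 6.00 min.

4. Mark the crossing in birch. At 10.0 min target and isomer both read 38.3%, so put the ratio there at 1.00.

5. Draw the level from cedar, whose last readings lie flat. Pool them to get the level ratio, target over isomer once the readings stop moving: 0.507. It lies below one, so expect isomer to lead.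

6. Check that birch gets there. Cedar is flat by 20.0 min, and birch has half its catalyst. Stretch the time in proportion to get 40.0 min, which is shorter than 80 min. So call the stretch past 40.0 min thermodynamic control, and commit to the level ratio at 80 min.

7. The forecast gives 11, 1 and 0.51, with isomer of the product ahead, holding that “birch should be at equilibrium”.

8. The flask gives 6.50, 1.03 and 0.472, with isomer of the product ahead. At 40.0 min it holds target 27.1% and isomer 56.6%, close to the 26.9% and 57.0% at 80.0 min. Apply the level ratio to the final isomer, 57.0%: it gives target 28.9%, against 26.9% in the flask.

    starting material + catalyst ⇌ target + catalyst, rate k1*[starting material]*[catalyst] forward; the back reaction follows from the equilibrium constant (K = 1.67, k = 14.3 L mol⁻¹ s⁻¹)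
    target ⇌ isomer of the product (K = 2.12, k = 0.00108 s⁻¹)
    isomer of the product + catalyst ⇌ starting material + catalyst, rate k3*[catalyst]*[isomer of the product] forward; the back reaction follows from the equilibrium constant (k = 0.436 L mol⁻¹ s⁻¹)
    solid substrate ⇌ starting material, rate k4*(cs4 - [starting material]) while solid is left; crystals form when [starting material] > cs4 (solubility = 0.760 M, k = 0.00859 s⁻¹)

9. Now take the flask with 0.40 M of solid substrate and the catalyst of birch. The reach is still 40.0 min, so the level ratio gives 0.507 at 80 min; the computed ratio is 0.472.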